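## Structural features

The target is a 2,3-dihydrobenzofuran neolignan: benzene ring A is fused through C3a–C7a to the oxygen heterocycle ring B (O1, C2, C3, C3a, C7a), and C2 carries the 4-hydroxy-3-methoxyphenyl ring C. Ring A is unsymmetrically substituted: O1 on C7a, a methoxy group on C7, a 3-(sulfooxy)propyl chain on C5 and C3 on C3a, so only C4 and C6 bear hydrogen. The two stereocentres C2 (S) and C3 (R) are neighbours and trans; C3 carries a hydroxymethyl group. Fragile points are the C2–O1 bond, which is benzylic to an electron-rich arene (it ionizes with acid and can be hydrogenolysed), and the alkyl hydrogen sulfate, a strong acid once free. Three hydroxyl groups (one phenol, two primary alcohols) must also be told apart so that only the end of the propyl chain is sulfated. The real difficulty is to combine a trans C2/C3 pair of fixed absolute configuration with a fully regiodefined substitution pattern on ring A. The key step uses the fact that O1, C7a, C3a, C3 and C2 are a γ-butyrolactone when C7a is a carbonyl carbon: both stereocentres are set on a simple trans lactone, and ring A is then completed across the vinylogous silyl ketene acetal C7a=C3a–C4=C5, whose polarity fixes the ring A pattern.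

## Logic of the disconnections

26 to 24 (through 25). The two O–CH2Ph bonds (phenol oxygen of ring C, oxygen of the C3 hydroxymethyl group) and the sulfate O–H are formed last. Both hydroxyl groups that must end free travel as the same kind of ether and are released together by hydrogenolysis, which a sulfate monoester salt withstands. Demand: the hydrogenolysis must stop before the benzylic C2–O1 bond reacts, and the acid form must be liberated cold and dilute.

24 to 23. The S–O bond is cut. 23 has exactly one free hydroxyl group, so the charged group enters one step from the end. Demand: a mild SO3 donor that spares the electron-rich arenes.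

23 to 22. The Si–O bond at the chain terminus is cut. The silyl ether is orthogonal to both benzyl ethers, so fluoride exposes only the alcohol meant for the sulfate.

22 to 20 (through 21) to 19. The C7–OCH3 bond is traced to a C7–acetyl bond: O–CH3 back to 21, O–acyl back to 20, and the C7–O bond of 20 back to the C7–C bond of 19 (Baeyer–Villiger retron). A carbonyl group at C7 is what makes the two-carbon partner of the annulation reactive and regiodirecting; an oxygen substituent could not do that. Demand: aryl, not methyl, must migrate, which the ortho oxygen O1 secures.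

19 to 16 + 17 (through 18). C5–C6 and C7–C7a are cut: ring A is divided into the diene C7a=C3a–C4=C5 of 16 and the two alkyne carbons (C6, C7) of 17. An arene with this pattern is thus assembled regiospecifically by polarity, with both stereocentres already in place. Demand: one regiochemistry of cycloaddition, loss of the silyloxy group and not of O1 from C7a, and conditions that leave C2 and C3 alone.

16 to 15. The O–Si bond of the ketene acetal and the C5–H bond are restored. 16 is only the silylated dienolate of 15, so a stable conjugated lactone is the storage form. Demand: deprotonation at C5 and not at C3, without conjugate addition of the base.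

15 to 13 (through 14) to 9 + 12. The C3a=C4 bond is cut (aldol condensation retron): C3a is the α-carbon of 9, C4 the carbonyl carbon of 12. One C–C bond joins the stereodefined lactone to C4, C5 and the whole side chain. Demand: an enolate of 9 that cannot eliminate (no leaving group β to C3a) and a dehydration that does not touch C3.

12 to 11 to 10. The aldehyde is returned to the alcohol and the Si–O bond is cut, which leads to a symmetric diol. Demand: monosilylation.

9 to 8 to 7 to 6. In turn the O–CH2Ph bond, the oxidation level of the carbon on C3, and the N–acyl bond to the auxiliary. The hydroxymethyl carbon is the carbonyl group through which C3 was made nucleophilic. Demand: cleavage and reduction without opening or reducing the lactone, and benzylation without alkoxide or strong acid.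

6 to 3 + 4 (through 5). C2–C3 (aldol) and O1–C7a (lactone) are cut. The C2–C3 bond joins the two stereocentres, so one auxiliary-controlled step sets both, and lactonization stores the syn aldol as the trans lactone. Demand: enolization on the imide side only, and the facial sense of the (S)-benzyl auxiliary.

3 to 1 + 2. The N–acyl bond is cut; 1, 2 and 4 are articles of commerce.

## Other disconnections considered

Alternative 1: The cut is C3–C3a, made as a ring contraction of the enantioenriched flavanone A1. PhI(OAc)2 (trivalent iodine) with HC(OMe)3 and acid would iodinate the enol ether of A1 at C3; ring A would then shift from the ketal carbon to C3 and give the trans methyl ester A2, whose ester becomes the hydroxymethyl group.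
- In favour: ring A comes complete from a simple phenol, so neither a benzannulation nor the acetyl-to-methoxy exchange is needed. The trans relation follows from the migration geometry and can be corrected by equilibration next to the ester.
- Against, here: the same intermediate can trigger a 1,2-shift of ring C from C2 to C3. That path is favoured by the para-alkoxy group that ring C carries, whereas ring A is activated at its migrating carbon only by O1. C2 of A1 can also erode under acid through reversible retro-oxa-Michael opening, and the electron-rich arenes are open to oxidation by the iodane.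
- Comparison: in structure A2 and 22 are of similar complexity, and the relay from C2 to C3 is the equal of the aldol for the trans relation. In mechanism the chosen plan is safer, because diene polarity and substrate substitution pull the same way, while here the substrate is biased towards the wrong migration. In step economy Alternative 1 is the better.

Alternative 2: The cuts are C3–C3a and the C–O bond of the hydroxymethyl group. Bu3SnH under air would convert the aryl iodide A3 into the C3a radical, which adds 5-exo to the vinyl group; the primary radical is captured by O2 and reduced in the flask to the alcohol A4.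
- In favour: ring B and the free hydroxymethyl group arise in one step, ring A is again bought complete, and 5-exo regiochemistry is secure. Benzylation of A4 would give 22, so the last three steps are shared. In step economy this alternative is better, and in functional-group tolerance at least equal.
- Against: C3 is created in the key step under substrate control only. The trans preference rests on a modest bias in the chair-like transition state, so a hard-to-separate cis isomer must be expected. The only stereocentre of A3 sits on a carbon that is allylic, benzylic to an electron-rich arene and bound to a di-ortho-substituted aryloxy group; forming that C–O bond enantioselectively and keeping it from ionizing or rearranging is the real problem. Oxygen capture must also outrun hydrogen transfer from the stannane, and tin residues must be removed.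
- Comparison: the chosen plan is longer, but it sets both centres by an auxiliary-controlled aldol before ring A exists and creates no stereocentre in its key step. The radical route would be the better plan if trans selectivity and the supply of A3 were secured.

Alternative 3: The cuts are C3a–C7a and C6–C7, so rings A and B arise together from the furan-tethered ethynyl ether A5. Ph3PAuNTf2 (monovalent gold) would activate the alkyne; the furan adds to the oxygen-bearing alkyne carbon, and the sequence of cyclopropyl carbene, ring opening, oxepine and arene oxide moves the furan oxygen onto C7. The product is the phenol A6, the same compound as 21.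
- In favour: two rings close in one catalytic step at ambient temperature, no stereocentre is touched, and the C7 oxygen is delivered directly, which saves step 12 and the first half of step 13. On convergence of the key step and economy after it this alternative is better. In regiochemical security it is equal, since furan-yne phenol syntheses with alkynyl ethers place the hydroxyl next to the heteroatom-bearing ring-fusion carbon.
- Against: A5 needs three awkward features at once. These are a furan substituted at its 2- and 4-positions, a C2/C3 pair with the furyl group on C3 (which the succinate aldol cannot supply), and an ethynyl ether on a secondary carbon benzylic to an electron-rich ring. That last motif is prone to sigmatropic rearrangement, retro-ene loss of ketene on mild warming, and ionization under a Lewis acid.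
- Comparison: the chosen plan keeps every intermediate before its key step a robust lactone, whereas here the risk is concentrated in a fragile precursor. Both key steps are regiochemically determined by polarity. The gain in steps after the key step would probably be used up on the longer way to A5.

Key step: step 11

Assumption: the target is taken as the free hydrogen sulfate as drawn; it is carried as the sodium salt and protonated only in the last operation, cold and dilute, because a free alkyl hydrogen sulfate is a strong acid.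

## Route

Step 1
Reactants: 1 (S)-4-benzyl-1,3-oxazolidin-2-one; 2 methyl 4-chloro-4-oxobutanoate
Product: 3 methyl 4-[(4S)-4-benzyl-2-oxo-1,3-oxazolidin-3-yl]-4-oxobutanoate
Conditions: n-BuLi, THF, −78 °C; then 2, −78 → 0 °C
Reagents that add atoms: none
Why: N-acylation of the lithiated oxazolidinone by the acid chloride, which is far more electrophilic than the methyl ester; no stereocentre is formed and the auxiliary centre is not enolizable.

Step 2
Reactants: 3 methyl 4-[(4S)-4-benzyl-2-oxo-1,3-oxazolidin-3-yl]-4-oxobutanoate; 4 4-(benzyloxy)-3-methoxybenzaldehyde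
Product: 6 (4S)-4-benzyl-3-{[(2S,3S)-2-[4-(benzyloxy)-3-methoxyphenyl]-5-oxooxolan-3-yl]carbonyl}-1,3-oxazolidin-2-one (trans lactone), via syn aldol adduct 5 (not isolated)
Conditions: Bu2BOTf, i-Pr2NEt, CH2Cl2, −78 → 0 °C; 4, −78 → 0 °C; pH 7 buffer, MeOH, H2O2, 0 °C; then PPTS (cat.), PhMe, 50 °C
Reagents that add atoms: none
Why: Evans boron aldol reaction followed by lactonization: Bu2BOTf and the amine enolize only the imide side (Z enolate), the Zimmerman-Traxler chair puts the aldehyde on the enolate face away from the benzyl group of the auxiliary and so sets C2 (S) and C3 as the syn pair, and the C2 alkoxide then closes on the methyl ester (O1-C7a), which turns the syn aldol into the trans lactone.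

Step 3
Reactants: 6 (4S)-4-benzyl-3-{[(2S,3S)-2-[4-(benzyloxy)-3-methoxyphenyl]-5-oxooxolan-3-yl]carbonyl}-1,3-oxazolidin-2-one
Product: 7 (2S,3S)-2-[4-(benzyloxy)-3-methoxyphenyl]-5-oxooxolane-3-carboxylic acid
Conditions: LiOH, H2O2, THF/H2O, 0 °C; Na2SO3; then 1 M HCl to pH 2
Reagents that add atoms: hydrogen peroxide, OO (as LiOOH it supplies the carboxyl OH oxygen)
Why: Hydroperoxide cleavage of the N-acyl oxazolidinone: LiOOH attacks the exocyclic carbonyl group selectively and is too weak a base to enolize C3; any lactone opened by hydroxide closes again on acidification.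

Step 4
Reactants: 7 (2S,3S)-2-[4-(benzyloxy)-3-methoxyphenyl]-5-oxooxolane-3-carboxylic acid
Product: 8 (4R,5S)-5-[4-(benzyloxy)-3-methoxyphenyl]-4-(hydroxymethyl)oxolan-2-one
Conditions: BH3·SMe2, THF, 0 °C → rt; MeOH
Reagents that add atoms: none
Why: Borane reduces a carboxylic acid (through its acyloxyborane) much faster than a lactone, so only the carboxyl group becomes the hydroxymethyl group; no stereocentre is affected.

Step 5
Reactants: 8 (4R,5S)-5-[4-(benzyloxy)-3-methoxyphenyl]-4-(hydroxymethyl)oxolan-2-one
Product: 9 (4R,5S)-5-[4-(benzyloxy)-3-methoxyphenyl]-4-[(benzyloxy)methyl]oxolan-2-one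
Conditions: 2-benzyloxy-1-methylpyridinium triflate, MgO, PhCF3, 83 °C
Reagents that add atoms: 2-benzyloxy-1-methylpyridinium trifluoromethanesulfonate, C[n+]1ccccc1OCc1ccccc1.[O-]S(=O)(=O)C(F)(F)F
Why: Neutral benzyl transfer from the 2-benzyloxypyridinium salt (Dudley benzylation) with MgO as acid scavenger: no alkoxide is formed, so the acyl group cannot move to the primary oxygen, and no strong acid is present that could ionize the electron-rich benzylic C2-O bond.

Step 6
Reactants: 10 pentane-1,5-diol
Product: 11 5-[(tert-butyldimethylsilyl)oxy]pentan-1-ol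
Conditions: NaH (1.0 equiv), THF, rt; TBSCl
Reagents that add atoms: tert-butyldimethylsilyl chloride, CC(C)(C)[Si](C)(C)Cl
Why: Monosilylation of a symmetric diol through its sparingly soluble monosodium alkoxide, which reacts once with the silyl chloride before a second deprotonation can occur.

Step 7
Reactants: 11 5-[(tert-butyldimethylsilyl)oxy]pentan-1-ol
Product: 12 5-[(tert-butyldimethylsilyl)oxy]pentanal
Conditions: TEMPO (cat.), PhI(OAc)2, CH2Cl2, rt
Reagents that add atoms: none
Why: Oxoammonium (TEMPO) oxidation with PhI(OAc)2 as terminal oxidant stops at the aldehyde and leaves the silyl ether alone.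

Step 8
Reactants: 9 (4R,5S)-5-[4-(benzyloxy)-3-methoxyphenyl]-4-[(benzyloxy)methyl]oxolan-2-one; 12 5-[(tert-butyldimethylsilyl)oxy]pentanal
Product: 13 (4R,5S)-5-[4-(benzyloxy)-3-methoxyphenyl]-4-[(benzyloxy)methyl]-3-{5-[(tert-butyldimethylsilyl)oxy]-1-hydroxypentyl}oxolan-2-one (diastereomer mixture at C3 of the lactone and at the carbinol carbon)
Conditions: LiN(i-Pr)2, THF, −78 °C; 12; AcOH, −78 °C
Reagents that add atoms: none
Why: Aldol addition of the lithium enolate of the lactone (C3a has no leaving group in the β-position) to the aldehyde at low temperature; the two new centres need no control because both disappear in steps 9 to 11.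

Step 9
Reactants: 13 (4R,5S)-5-[4-(benzyloxy)-3-methoxyphenyl]-4-[(benzyloxy)methyl]-3-{5-[(tert-butyldimethylsilyl)oxy]-1-hydroxypentyl}oxolan-2-one
Product: 15 (3E,4R,5S)-5-[4-(benzyloxy)-3-methoxyphenyl]-4-[(benzyloxy)methyl]-3-{5-[(tert-butyldimethylsilyl)oxy]pentylidene}oxolan-2-one, via mesylate 14 (not isolated)
Conditions: MsCl, Et3N, CH2Cl2, 0 °C; then DBU, rt
Reagents that add atoms: none
Why: Mesylation and E1cB elimination give the conjugated alkylidene lactone (C3a=C4), the E isomer being favoured; C3-H is only cross-conjugated with the carbonyl group and is not removed by DBU, and either alkene geometry leads to the same diene in step 10.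

Step 10
Reactants: 15 (3E,4R,5S)-5-[4-(benzyloxy)-3-methoxyphenyl]-4-[(benzyloxy)methyl]-3-{5-[(tert-butyldimethylsilyl)oxy]pentylidene}oxolan-2-one
Product: 16 tert-butyl{[(4R,5S)-5-[4-(benzyloxy)-3-methoxyphenyl]-4-[(benzyloxy)methyl]-3-[(1E)-5-{[tert-butyl(dimethyl)silyl]oxy}pent-1-en-1-yl]-4,5-dihydrofuran-2-yl]oxy}dimethylsilane (vinylketene silyl acetal)
Conditions: LiN(i-Pr)2, THF/DMPU, −78 °C; TBSCl, −78 → 0 °C; volatiles removed in vacuo, pentane, filtration under Ar; used crude
Reagents that add atoms: tert-butyldimethylsilyl chloride, CC(C)(C)[Si](C)(C)Cl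
Why: Vinylogous (γ) enolization at C5 and O-silylation of the dienolate, the standard preparation of vinylketene silyl acetals; DMPU suppresses conjugate addition of the amide and directs silylation to oxygen, C3-H is not acidified by the carbonyl group because it is cross-conjugated, and the new C4=C5 bond forms trans.

Step 11
Reactants: 16 tert-butyl{[(4R,5S)-5-[4-(benzyloxy)-3-methoxyphenyl]-4-[(benzyloxy)methyl]-3-[(1E)-5-{[tert-butyl(dimethyl)silyl]oxy}pent-1-en-1-yl]-4,5-dihydrofuran-2-yl]oxy}dimethylsilane; 17 but-3-yn-2-one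
Product: 19 1-[(2S,3R)-2-[4-(benzyloxy)-3-methoxyphenyl]-3-[(benzyloxy)methyl]-5-{3-[(tert-butyldimethylsilyl)oxy]propyl}-2,3-dihydro-1-benzofuran-7-yl]ethan-1-one, via cycloadduct 18 (not isolated)
Conditions: 17 (3 equiv), 2,6-di-tert-butyl-4-methylpyridine (0.1 equiv), PhMe, rt → 80 °C, sealed tube
Reagents that add atoms: none
Why: The 1-alkoxy-1-silyloxy diene is polarized so that its remote terminus C5 is the nucleophilic end; C5 bonds to the unsubstituted β-carbon of the ynone (C5-C6) and the acetal carbon C7a to the acyl-bearing carbon (C7-C7a), in one asynchronous (4+2) transition state or through a short-lived zwitterion that closes at once, so only the 7-acetyl pattern can arise. The closest known reaction type is the Diels-Alder benzannulation of vinylketene silyl acetals with acetylenic ketones and esters, in which the cyclohexa-1,4-diene aromatizes by 1,4-loss of silanol. Ring A is closed by (4+2) cycloaddition on the s-cis diene C7a=C3a-C4=C5; ring B already holds C7a=C3a and the C3a-C4 single bond rotates freely. No stereocentre of the target is formed: C5 and C7a of 18 are transient and both become sp2, while C2 and C3 lie outside the diene and are untouched under neutral, aprotic conditions. The selectivity that matters is which oxygen leaves C7a: because the cycloaddition is suprafacial on the E diene, the silyloxy group (inside substituent) and H-5 end up cis and can both take flagpole positions of the boat, in line with the flanking π bonds, whereas the C7a-O1 bond is held near the ring plane by the five-membered ring and is trans to H-5. Syn 1,4-loss of t-BuMe2SiOH, whose silanolate is also the better leaving group, is therefore preferred over opening of ring B. The robust t-BuMe2Si group (in place of Me3Si) and the hindered pyridine buffer keep the ketal from being desilylated or protonated, which would open ring B through the hemiketal.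

Step 12
Reactants: 19 1-[(2S,3R)-2-[4-(benzyloxy)-3-methoxyphenyl]-3-[(benzyloxy)methyl]-5-{3-[(tert-butyldimethylsilyl)oxy]propyl}-2,3-dihydro-1-benzofuran-7-yl]ethan-1-one
Product: 20 (2S,3R)-2-[4-(benzyloxy)-3-methoxyphenyl]-3-[(benzyloxy)methyl]-5-{3-[(tert-butyldimethylsilyl)oxy]propyl}-2,3-dihydro-1-benzofuran-7-yl acetate
Conditions: mCPBA, CH2Cl2, 0 °C → rt
Reagents that add atoms: 3-chloroperoxybenzoic acid, OOC(=O)c1cccc(Cl)c1
Why: Baeyer-Villiger oxidation: in the Criegee intermediate the electron-rich aryl group (ortho oxygen O1) migrates far more readily than methyl, so the C7-C bond is replaced by C7-O at the same position; ethers and the silyl ether are inert to the peracid.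

Step 13
Reactants: 20 (2S,3R)-2-[4-(benzyloxy)-3-methoxyphenyl]-3-[(benzyloxy)methyl]-5-{3-[(tert-butyldimethylsilyl)oxy]propyl}-2,3-dihydro-1-benzofuran-7-yl acetate
Product: 22 tert-butyl{3-[(2S,3R)-2-[4-(benzyloxy)-3-methoxyphenyl]-3-[(benzyloxy)methyl]-7-methoxy-2,3-dihydro-1-benzofuran-5-yl]propoxy}dimethylsilane, via 7-hydroxy phenol 21 (not isolated)
Conditions: K2CO3, MeOH, rt; evaporate; MeI, K2CO3, DMF, rt
Reagents that add atoms: iodomethane, CI
Why: Base-catalysed transesterification frees the phenoxide, which is the only nucleophile present for the Williamson methylation; the alkyl silyl ether and the benzyl ethers are stable to carbonate.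

Step 14
Reactants: 22 tert-butyl{3-[(2S,3R)-2-[4-(benzyloxy)-3-methoxyphenyl]-3-[(benzyloxy)methyl]-7-methoxy-2,3-dihydro-1-benzofuran-5-yl]propoxy}dimethylsilane
Product: 23 3-[(2S,3R)-2-[4-(benzyloxy)-3-methoxyphenyl]-3-[(benzyloxy)methyl]-7-methoxy-2,3-dihydro-1-benzofuran-5-yl]propan-1-ol
Conditions: Bu4NF, AcOH, THF, rt
Reagents that add atoms: none
Why: Fluoride cleaves the Si-O bond (strong Si-F bond); buffering with acetic acid keeps the medium near neutral, and benzyl and methyl ethers do not react.

Step 15
Reactants: 23 3-[(2S,3R)-2-[4-(benzyloxy)-3-methoxyphenyl]-3-[(benzyloxy)methyl]-7-methoxy-2,3-dihydro-1-benzofuran-5-yl]propan-1-ol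
Product: 24 sodium 3-[(2S,3R)-2-[4-(benzyloxy)-3-methoxyphenyl]-3-[(benzyloxy)methyl]-7-methoxy-2,3-dihydro-1-benzofuran-5-yl]propyl sulfate
Conditions: SO3·pyridine, pyridine, rt; aq NaHCO3
Reagents that add atoms: sulfur trioxide-pyridine complex, O=S(=O)([O-])[n+]1ccccc1; sodium hydrogen carbonate, [Na+].OC([O-])=O
Why: O-Sulfation of the only free hydroxyl group with the mild SO3 donor SO3·pyridine; exchange to the sodium salt removes pyridine, which would slow the hydrogenolysis, and gives a salt that is stable to handling.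

Step 16
Reactants: 24 sodium 3-[(2S,3R)-2-[4-(benzyloxy)-3-methoxyphenyl]-3-[(benzyloxy)methyl]-7-methoxy-2,3-dihydro-1-benzofuran-5-yl]propyl sulfate
Product: 26 3-[(2S,3R)-2-(4-hydroxy-3-methoxyphenyl)-3-(hydroxymethyl)-7-methoxy-2,3-dihydro-1-benzofuran-5-yl]propyl hydrogen sulfate, via debenzylated sodium salt 25 (not isolated)
Conditions: H2 (1 atm), Pd/C, MeOH, rt; filter; HCl (1.0 equiv), H2O, 0 °C; C18 desalting, freeze-drying
Reagents that add atoms: none
Why: Hydrogenolysis on Pd/C cleaves both benzyl ethers (aryl ether first, alkyl ether more slowly) while sulfate monoester salts are inert to hydrogen; the reaction is stopped at the uptake of two equivalents to spare the benzylic C2-O1 bond, and one equivalent of acid in the cold then gives the hydrogen sulfate without touching C2 or C3.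

## Compound list

1 | (S)-4-benzyl-1,3-oxazolidin-2-one | O=C1OC[C@H](Cc2ccccc2)N1 | starting material
2 | methyl 4-chloro-4-oxobutanoate | COC(=O)CCC(=O)Cl | starting material
3 | methyl 4-[(4S)-4-benzyl-2-oxo-1,3-oxazolidin-3-yl]-4-oxobutanoate | COC(=O)CCC(=O)N1[C@@H](Cc2ccccc2)COC1=O | intermediate
4 | 4-(benzyloxy)-3-methoxybenzaldehyde | COc1cc(C=O)ccc1OCc1ccccc1 | starting material
5 | methyl (3S,4S)-4-[4-(benzyloxy)-3-methoxyphenyl]-3-{[(4S)-4-benzyl-2-oxo-1,3-oxazolidin-3-yl]carbonyl}-4-hydroxybutanoate (syn aldol adduct, not isolated) | COc1cc([C@@H](O)[C@H](CC(=O)OC)C(=O)N2[C@@H](Cc3ccccc3)COC2=O)ccc1OCc1ccccc1 | intermediate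
6 | (4S)-4-benzyl-3-{[(2S,3S)-2-[4-(benzyloxy)-3-methoxyphenyl]-5-oxooxolan-3-yl]carbonyl}-1,3-oxazolidin-2-one | COc1cc([C@H]2OC(=O)C[C@@H]2C(=O)N2[C@@H](Cc3ccccc3)COC2=O)ccc1OCc1ccccc1 | intermediate
7 | (2S,3S)-2-[4-(benzyloxy)-3-methoxyphenyl]-5-oxooxolane-3-carboxylic acid | COc1cc([C@H]2OC(=O)C[C@@H]2C(=O)O)ccc1OCc1ccccc1 | intermediate
8 | (4R,5S)-5-[4-(benzyloxy)-3-methoxyphenyl]-4-(hydroxymethyl)oxolan-2-one | COc1cc([C@H]2OC(=O)C[C@@H]2CO)ccc1OCc1ccccc1 | intermediate
9 | (4R,5S)-5-[4-(benzyloxy)-3-methoxyphenyl]-4-[(benzyloxy)methyl]oxolan-2-one | COc1cc([C@H]2OC(=O)C[C@@H]2COCc2ccccc2)ccc1OCc1ccccc1 | intermediate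
10 | pentane-1,5-diol | OCCCCCO | starting material
11 | 5-[(tert-butyldimethylsilyl)oxy]pentan-1-ol | CC(C)(C)[Si](C)(C)OCCCCCO | intermediate
12 | 5-[(tert-butyldimethylsilyl)oxy]pentanal | CC(C)(C)[Si](C)(C)OCCCCC=O | intermediate
13 | (4R,5S)-5-[4-(benzyloxy)-3-methoxyphenyl]-4-[(benzyloxy)methyl]-3-{5-[(tert-butyldimethylsilyl)oxy]-1-hydroxypentyl}oxolan-2-one (diastereomer mixture at the two new centres) | COc1cc([C@H]2OC(=O)C(C(O)CCCCO[Si](C)(C)C(C)(C)C)[C@@H]2COCc2ccccc2)ccc1OCc1ccccc1 | intermediate
14 | methanesulfonate of 13 (not isolated) | COc1cc([C@H]2OC(=O)C(C(OS(C)(=O)=O)CCCCO[Si](C)(C)C(C)(C)C)[C@@H]2COCc2ccccc2)ccc1OCc1ccccc1 | intermediate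
15 | (3E,4R,5S)-5-[4-(benzyloxy)-3-methoxyphenyl]-4-[(benzyloxy)methyl]-3-{5-[(tert-butyldimethylsilyl)oxy]pentylidene}oxolan-2-one | COc1cc([C@H]2OC(=O)/C(=C/CCCCO[Si](C)(C)C(C)(C)C)[C@@H]2COCc2ccccc2)ccc1OCc1ccccc1 | intermediate
16 | tert-butyl{[(4R,5S)-5-[4-(benzyloxy)-3-methoxyphenyl]-4-[(benzyloxy)methyl]-3-[(1E)-5-{[tert-butyl(dimethyl)silyl]oxy}pent-1-en-1-yl]-4,5-dihydrofuran-2-yl]oxy}dimethylsilane | COc1cc([C@H]2OC(O[Si](C)(C)C(C)(C)C)=C(/C=C/CCCO[Si](C)(C)C(C)(C)C)[C@@H]2COCc2ccccc2)ccc1OCc1ccccc1 | intermediate
17 | but-3-yn-2-one | CC(=O)C#C | starting material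
18 | 1-[(2S,3R)-2-[4-(benzyloxy)-3-methoxyphenyl]-3-[(benzyloxy)methyl]-7a-[(tert-butyldimethylsilyl)oxy]-5-{3-[(tert-butyldimethylsilyl)oxy]propyl}-2,3,5,7a-tetrahydro-1-benzofuran-7-yl]ethan-1-one (cycloadduct, not isolated; C5 and C7a transient, silyloxy group cis to H-5) | COc1cc([C@H]2OC3(O[Si](C)(C)C(C)(C)C)C(C(C)=O)=CC(CCCO[Si](C)(C)C(C)(C)C)C=C3[C@@H]2COCc2ccccc2)ccc1OCc1ccccc1 | intermediate
19 | 1-[(2S,3R)-2-[4-(benzyloxy)-3-methoxyphenyl]-3-[(benzyloxy)methyl]-5-{3-[(tert-butyldimethylsilyl)oxy]propyl}-2,3-dihydro-1-benzofuran-7-yl]ethan-1-one | COc1cc([C@H]2Oc3c(C(C)=O)cc(CCCO[Si](C)(C)C(C)(C)C)cc3[C@@H]2COCc2ccccc2)ccc1OCc1ccccc1 | intermediate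
20 | (2S,3R)-2-[4-(benzyloxy)-3-methoxyphenyl]-3-[(benzyloxy)methyl]-5-{3-[(tert-butyldimethylsilyl)oxy]propyl}-2,3-dihydro-1-benzofuran-7-yl acetate | COc1cc([C@H]2Oc3c(OC(C)=O)cc(CCCO[Si](C)(C)C(C)(C)C)cc3[C@@H]2COCc2ccccc2)ccc1OCc1ccccc1 | intermediate
21 | (2S,3R)-2-[4-(benzyloxy)-3-methoxyphenyl]-3-[(benzyloxy)methyl]-5-{3-[(tert-butyldimethylsilyl)oxy]propyl}-2,3-dihydro-1-benzofuran-7-ol (not isolated) | COc1cc([C@H]2Oc3c(O)cc(CCCO[Si](C)(C)C(C)(C)C)cc3[C@@H]2COCc2ccccc2)ccc1OCc1ccccc1 | intermediate
22 | tert-butyl{3-[(2S,3R)-2-[4-(benzyloxy)-3-methoxyphenyl]-3-[(benzyloxy)methyl]-7-methoxy-2,3-dihydro-1-benzofuran-5-yl]propoxy}dimethylsilane | COc1cc([C@H]2Oc3c(OC)cc(CCCO[Si](C)(C)C(C)(C)C)cc3[C@@H]2COCc2ccccc2)ccc1OCc1ccccc1 | intermediate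
23 | 3-[(2S,3R)-2-[4-(benzyloxy)-3-methoxyphenyl]-3-[(benzyloxy)methyl]-7-methoxy-2,3-dihydro-1-benzofuran-5-yl]propan-1-ol | COc1cc([C@H]2Oc3c(OC)cc(CCCO)cc3[C@@H]2COCc2ccccc2)ccc1OCc1ccccc1 | intermediate
24 | sodium 3-[(2S,3R)-2-[4-(benzyloxy)-3-methoxyphenyl]-3-[(benzyloxy)methyl]-7-methoxy-2,3-dihydro-1-benzofuran-5-yl]propyl sulfate | COc1cc([C@H]2Oc3c(OC)cc(CCCOS(=O)(=O)[O-])cc3[C@@H]2COCc2ccccc2)ccc1OCc1ccccc1.[Na+] | intermediate
25 | sodium 3-[(2S,3R)-2-(4-hydroxy-3-methoxyphenyl)-3-(hydroxymethyl)-7-methoxy-2,3-dihydro-1-benzofuran-5-yl]propyl sulfate (not isolated) | COc1cc([C@H]2Oc3c(OC)cc(CCCOS(=O)(=O)[O-])cc3[C@@H]2CO)ccc1O.[Na+] | intermediate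
26 | 3-[(2S,3R)-2-(4-hydroxy-3-methoxyphenyl)-3-(hydroxymethyl)-7-methoxy-2,3-dihydro-1-benzofuran-5-yl]propyl hydrogen sulfate | COc1cc([C@H]2Oc3c(OC)cc(CCCOS(=O)(=O)O)cc3[C@@H]2CO)ccc1O | target

## Step count and least certain steps

Total: 16 steps. Longest linear sequence: 14 steps (steps 1 to 5 and 8 to 16, from 1); steps 6 and 7 are the two-step branch to 12.

Step 11 (key step). The most likely failure is departure of the ring oxygen O1 instead of the silyloxy group from C7a, that is, opening of ring B. This would happen if the silyl ketal of 18 is desilylated or protonated before the syn elimination; oligomerization of 17 is a second risk. The fallback sets out from 16 and comes back at 19, and it turns the ring opening into the intended path. The cycloaddition is run as before at room temperature, and the crude mixture is then stirred with K2CO3 in MeOH. This cleaves the silyl ketal and any aryl silyl ether but not the alkyl silyl ether, and funnels everything that has not become 19 into the ring-opened ortho-hydroxy ketone 1-{3-[(1S,2R)-3-(benzyloxy)-1-[4-(benzyloxy)-3-methoxyphenyl]-1-hydroxypropan-2-yl]-5-{3-[(tert-butyldimethylsilyl)oxy]propyl}-2-hydroxyphenyl}ethan-1-one F1. Ring B is then closed again with catalytic camphorsulfonic acid in CH2Cl2 over 4 Å sieves at 0 °C. This is an acid-catalysed cyclodehydration through the para-alkoxybenzylic cation, the classical entry to trans-2-aryl-2,3-dihydrobenzofurans. Because the closure is reversible, the intact C3 centre steers C2 into the trans arrangement, whatever happened at C2 on the way.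

Step 10. The most likely failure is conjugate addition of the amide to C4, or attack at the carbonyl group, in competition with removal of a C5 proton; hydrolysis of the ketene acetal during isolation is the other risk. The fallback sets out from 15 and comes back at 19, and it needs no leaving group at C7a.
- i-Bu2AlH (CH2Cl2, −78 °C) reduces the lactone to the lactol (3E,4R,5S)-5-[4-(benzyloxy)-3-methoxyphenyl]-4-[(benzyloxy)methyl]-3-{5-[(tert-butyldimethylsilyl)oxy]pentylidene}oxolan-2-ol F2.
- PPTS (cat.) in PhMe over 4 Å sieves at 60 °C dehydrates it through the allyl oxocarbenium ion, which can lose a proton only from C5. The product is the cyclic dienyl ether tert-butyl({(4E)-5-[(4R,5S)-5-[4-(benzyloxy)-3-methoxyphenyl]-4-[(benzyloxy)methyl]-4,5-dihydrofuran-3-yl]pent-4-en-1-yl}oxy)dimethylsilane F3.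
- This 1-alkoxy diene has the same polarity as 16. It adds 17 thermally to give the cyclohexa-1,4-diene 1-[(2S,3R)-2-[4-(benzyloxy)-3-methoxyphenyl]-3-[(benzyloxy)methyl]-5-{3-[(tert-butyldimethylsilyl)oxy]propyl}-2,3,5,7a-tetrahydro-1-benzofuran-7-yl]ethan-1-one F4.
- DDQ (1 equiv, PhMe, 0 °C) dehydrogenates F4 to 19.

Step 5. The most likely failure is acyl transfer within the hydroxy lactone, in which the primary oxygen captures the carbonyl group and releases the C2 hydroxyl. Ionization of the electron-rich benzylic C–O bond at 83 °C with loss of the trans relation, and C-benzylation of ring C, are further risks. The fallback sets out from 1 and 4 and comes back at 9. It introduces the benzyl ether while no lactone exists, and it also replaces steps 1 to 4.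
- 1 is acylated (n-BuLi, then pent-4-enoyl chloride) to (4S)-4-benzyl-3-(pent-4-enoyl)-1,3-oxazolidin-2-one F5.
- The Bu2BOTf/i-Pr2NEt aldol reaction with 4 gives, with the same facial sense as step 2, the syn adduct (4S)-4-benzyl-3-[(2S)-2-{(S)-[4-(benzyloxy)-3-methoxyphenyl](hydroxy)methyl}pent-4-enoyl]-1,3-oxazolidin-2-one F6.
- LiBH4 (THF, MeOH, 0 °C) removes the auxiliary and gives the diol (1S,2R)-1-[4-(benzyloxy)-3-methoxyphenyl]-2-(prop-2-en-1-yl)propane-1,3-diol F7.
- Bu2SnO (PhMe, reflux), then BnBr and Bu4NBr, benzylates the primary oxygen through the stannylene acetal and gives (1S,2R)-2-[(benzyloxy)methyl]-1-[4-(benzyloxy)-3-methoxyphenyl]pent-4-en-1-ol F8.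
- OsO4 (cat.), NaIO4 and 2,6-lutidine in dioxane/H2O cleave the alkene; the aldehyde is captured by the C2 hydroxyl as the lactol (4R,5S)-5-[4-(benzyloxy)-3-methoxyphenyl]-4-[(benzyloxy)methyl]oxolan-2-ol F9.
- TEMPO (cat.) and PhI(OAc)2 oxidize F9 to 9.

Step 16. The most likely failure is over-reduction: hydrogenolysis of the benzylic C2–O1 bond while the slower alkyl benzyl ether is still being cleaved, at a stage where the polar sulfate cannot be purified on silica. Acid-catalysed loss of the sulfate is a second risk if the free acid is concentrated warm. The fallback sets out from 22 and comes back at 25. It moves the hydrogenolysis to a neutral, chromatographable stage and ends with base-labile esters, to which a sulfate monoester is stable.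
- H2 and Pd/C in EtOAc convert 22 into 4-[(2S,3R)-5-{3-[(tert-butyldimethylsilyl)oxy]propyl}-3-(hydroxymethyl)-7-methoxy-2,3-dihydro-1-benzofuran-2-yl]-2-methoxyphenol F10.
- Ac2O in pyridine gives the diacetate 4-[(2S,3R)-3-(acetoxymethyl)-5-{3-[(tert-butyldimethylsilyl)oxy]propyl}-7-methoxy-2,3-dihydro-1-benzofuran-2-yl]-2-methoxyphenyl acetate F11.
- HF·pyridine in THF/pyridine frees the chain alcohol 4-[(2S,3R)-3-(acetoxymethyl)-5-(3-hydroxypropyl)-7-methoxy-2,3-dihydro-1-benzofuran-2-yl]-2-methoxyphenyl acetate F12.
- SO3·pyridine, then NaHCO3, gives sodium 3-[(2S,3R)-3-(acetoxymethyl)-2-[4-(acetyloxy)-3-methoxyphenyl]-7-methoxy-2,3-dihydro-1-benzofuran-5-yl]propyl sulfate F13.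
- Na2CO3 in MeOH removes both acetates and gives 25, which is acidified as in step 16.

## Further compounds

F1 | step 11 | 1-{3-[(1S,2R)-3-(benzyloxy)-1-[4-(benzyloxy)-3-methoxyphenyl]-1-hydroxypropan-2-yl]-5-{3-[(tert-butyldimethylsilyl)oxy]propyl}-2-hydroxyphenyl}ethan-1-one | COc1cc([C@@H](O)[C@@H](COCc2ccccc2)c2cc(CCCO[Si](C)(C)C(C)(C)C)cc(C(C)=O)c2O)ccc1OCc1ccccc1
F2 | step 10 | (3E,4R,5S)-5-[4-(benzyloxy)-3-methoxyphenyl]-4-[(benzyloxy)methyl]-3-{5-[(tert-butyldimethylsilyl)oxy]pentylidene}oxolan-2-ol | COc1cc([C@H]2OC(O)/C(=C/CCCCO[Si](C)(C)C(C)(C)C)[C@@H]2COCc2ccccc2)ccc1OCc1ccccc1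
F3 | step 10 | tert-butyl({(4E)-5-[(4R,5S)-5-[4-(benzyloxy)-3-methoxyphenyl]-4-[(benzyloxy)methyl]-4,5-dihydrofuran-3-yl]pent-4-en-1-yl}oxy)dimethylsilane | COc1cc([C@H]2OC=C(/C=C/CCCO[Si](C)(C)C(C)(C)C)[C@@H]2COCc2ccccc2)ccc1OCc1ccccc1
F4 | step 10 | 1-[(2S,3R)-2-[4-(benzyloxy)-3-methoxyphenyl]-3-[(benzyloxy)methyl]-5-{3-[(tert-butyldimethylsilyl)oxy]propyl}-2,3,5,7a-tetrahydro-1-benzofuran-7-yl]ethan-1-one | COc1cc([C@H]2OC3C(C(C)=O)=CC(CCCO[Si](C)(C)C(C)(C)C)C=C3[C@@H]2COCc2ccccc2)ccc1OCc1ccccc1
F5 | step 5 | (4S)-4-benzyl-3-(pent-4-enoyl)-1,3-oxazolidin-2-one | C=CCCC(=O)N1[C@@H](Cc2ccccc2)COC1=O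
F6 | step 5 | (4S)-4-benzyl-3-[(2S)-2-{(S)-[4-(benzyloxy)-3-methoxyphenyl](hydroxy)methyl}pent-4-enoyl]-1,3-oxazolidin-2-one | COc1cc([C@@H](O)[C@H](CC=C)C(=O)N2[C@@H](Cc3ccccc3)COC2=O)ccc1OCc1ccccc1
F7 | step 5 | (1S,2R)-1-[4-(benzyloxy)-3-methoxyphenyl]-2-(prop-2-en-1-yl)propane-1,3-diol | COc1cc([C@@H](O)[C@H](CC=C)CO)ccc1OCc1ccccc1
F8 | step 5 | (1S,2R)-2-[(benzyloxy)methyl]-1-[4-(benzyloxy)-3-methoxyphenyl]pent-4-en-1-ol | COc1cc([C@@H](O)[C@H](CC=C)COCc2ccccc2)ccc1OCc1ccccc1
F9 | step 5 | (4R,5S)-5-[4-(benzyloxy)-3-methoxyphenyl]-4-[(benzyloxy)methyl]oxolan-2-ol | COc1cc([C@H]2OC(O)C[C@@H]2COCc2ccccc2)ccc1OCc1ccccc1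
F10 | step 16 | 4-[(2S,3R)-5-{3-[(tert-butyldimethylsilyl)oxy]propyl}-3-(hydroxymethyl)-7-methoxy-2,3-dihydro-1-benzofuran-2-yl]-2-methoxyphenol | COc1cc([C@H]2Oc3c(OC)cc(CCCO[Si](C)(C)C(C)(C)C)cc3[C@@H]2CO)ccc1O
F11 | step 16 | 4-[(2S,3R)-3-(acetoxymethyl)-5-{3-[(tert-butyldimethylsilyl)oxy]propyl}-7-methoxy-2,3-dihydro-1-benzofuran-2-yl]-2-methoxyphenyl acetate | COc1cc([C@H]2Oc3c(OC)cc(CCCO[Si](C)(C)C(C)(C)C)cc3[C@@H]2COC(C)=O)ccc1OC(C)=O
F12 | step 16 | 4-[(2S,3R)-3-(acetoxymethyl)-5-(3-hydroxypropyl)-7-methoxy-2,3-dihydro-1-benzofuran-2-yl]-2-methoxyphenyl acetate | COc1cc([C@H]2Oc3c(OC)cc(CCCO)cc3[C@@H]2COC(C)=O)ccc1OC(C)=O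
F13 | step 16 | sodium 3-[(2S,3R)-3-(acetoxymethyl)-2-[4-(acetyloxy)-3-methoxyphenyl]-7-methoxy-2,3-dihydro-1-benzofuran-5-yl]propyl sulfate | COc1cc([C@H]2Oc3c(OC)cc(CCCOS(=O)(=O)[O-])cc3[C@@H]2COC(C)=O)ccc1OC(C)=O.[Na+]
A1 | alternative 1 | (2S)-2-[4-(benzyloxy)-3-methoxyphenyl]-6-{3-[(tert-butyldiphenylsilyl)oxy]propyl}-8-methoxy-2,3-dihydro-4H-chromen-4-one | COc1cc([C@@H]2CC(=O)c3cc(CCCO[Si](c4ccccc4)(c4ccccc4)C(C)(C)C)cc(OC)c3O2)ccc1OCc1ccccc1
A2 | alternative 1 | methyl (2S,3S)-2-[4-(benzyloxy)-3-methoxyphenyl]-5-{3-[(tert-butyldiphenylsilyl)oxy]propyl}-7-methoxy-2,3-dihydro-1-benzofuran-3-carboxylate | COc1cc([C@H]2Oc3c(OC)cc(CCCO[Si](c4ccccc4)(c4ccccc4)C(C)(C)C)cc3[C@@H]2C(=O)OC)ccc1OCc1ccccc1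
A3 | alternative 2 | tert-butyl[3-(4-{[(1S)-1-[4-(benzyloxy)-3-methoxyphenyl]prop-2-en-1-yl]oxy}-3-iodo-5-methoxyphenyl)propoxy]dimethylsilane | COc1cc([C@H](C=C)Oc2c(I)cc(CCCO[Si](C)(C)C(C)(C)C)cc2OC)ccc1OCc1ccccc1
A4 | alternative 2 | {(2S,3R)-2-[4-(benzyloxy)-3-methoxyphenyl]-5-{3-[(tert-butyldimethylsilyl)oxy]propyl}-7-methoxy-2,3-dihydro-1-benzofuran-3-yl}methanol | COc1cc([C@H]2Oc3c(OC)cc(CCCO[Si](C)(C)C(C)(C)C)cc3[C@@H]2CO)ccc1OCc1ccccc1
A5 | alternative 3 | tert-butyl(3-{5-[(2R,3S)-1-(benzyloxy)-3-[4-(benzyloxy)-3-methoxyphenyl]-3-(ethynyloxy)propan-2-yl]furan-3-yl}propoxy)dimethylsilane | COc1cc([C@@H](OC#C)[C@@H](COCc2ccccc2)c2cc(CCCO[Si](C)(C)C(C)(C)C)co2)ccc1OCc1ccccc1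
A6 | alternative 3 | (2S,3R)-2-[4-(benzyloxy)-3-methoxyphenyl]-3-[(benzyloxy)methyl]-5-{3-[(tert-butyldimethylsilyl)oxy]propyl}-2,3-dihydro-1-benzofuran-7-ol (identical with 21) | COc1cc([C@H]2Oc3c(O)cc(CCCO[Si](C)(C)C(C)(C)C)cc3[C@@H]2COCc2ccccc2)ccc1OCc1ccccc1
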